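**Strategy.** Ring B is not bought as an arene but grown from a pyrylium ring. Its substitution pattern, hydroxyl on C3′, benzyl on the adjacent C4′ and the ethano bridge on C1′ meta to oxygen, is what a 2-(2-arylethyl)-4-alkylpyrylium cation yields when hydroxide opens it and the side-chain methylene next to the resulting ketone closes onto the unmasked aldehyde. One operation thus forms the C4′–C5′ bond, closes ring B and leaves only this phenol unprotected. The precursor is a pyrylium tetrafluoroborate carrying the fully benzylated ring A on a C4 ethyl arm and a 4-benzyloxyphenethyl group on C2; it is assembled by adding a ring A phenethyl Grignard to a 2-substituted 4-pyranone.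

Key step: step 8

Remarks on the chemistry: 3-bromo-5-methoxyphenol, 2-methyl-4H-pyran-4-one, 4-(benzyloxy)benzyl chloride and 4-(benzyloxy)benzyl bromide are assumed to be commercial. The target has no stereocentre; the transient pyranols 15 and 17 are racemic and their stereocentres disappear on aromatisation. ArA stands for the ring A aryl group 3-(benzyloxy)-2,6-bis[4-(benzyloxy)benzyl]-5-methoxyphenyl. In step 4 two molecules of chloride 6 are built into each molecule of product: one is entered as reactant 6 and the other on the line of reagents that add atoms.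

**Step 1**
Reactants: 1 3-bromo-5-methoxyphenol
Product: 2 1-(benzyloxy)-3-bromo-5-methoxybenzene
Conditions: BnBr, K2CO3, DMF, rt
Reagents that add atoms: benzyl bromide, BrCc1ccccc1
Why: Williamson etherification of the phenoxide with a reactive benzylic bromide should be clean, the aryl bromide being inert under these conditions.

**Step 2**
Reactants: 2 1-(benzyloxy)-3-bromo-5-methoxybenzene
Product: 4 2-[3-(benzyloxy)-5-methoxyphenyl]ethan-1-ol, via aryllithium 3 (not isolated)
Conditions: n-BuLi, THF, −78 °C; ethylene oxide, BF3·OEt2, −78 °C; H2O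
Reagents that add atoms: ethylene oxide (oxirane), C1CO1
Why: Bromine–lithium exchange at −78 °C is faster than any attack on the benzyl ether, and the aryllithium should open the Lewis-acid-activated epoxide to give the 2-arylethanol in one operation.

**Step 3**
Reactants: 4 2-[3-(benzyloxy)-5-methoxyphenyl]ethan-1-ol
Product: 5 2-[3-(benzyloxy)-2,6-dibromo-5-methoxyphenyl]ethan-1-ol
Conditions: NBS (2.05 equiv), MeCN, 0 °C → rt, dark
Reagents that add atoms: N-bromosuccinimide (two equivalents react), O=C1CCC(=O)N1Br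
Why: Electrophilic aromatic bromination of a resorcinol diether should go para to one alkoxy group and ortho to the other, so C2 and C6 react while C4 between the two alkoxy groups is spared, and the primary alcohol is not oxidised under these conditions.

**Step 4**
Reactants: 5 2-[3-(benzyloxy)-2,6-dibromo-5-methoxyphenyl]ethan-1-ol; 6 4-(benzyloxy)benzyl chloride (first of the two equivalents that are incorporated)
Product: 8 2-{3-(benzyloxy)-2,6-bis[4-(benzyloxy)benzyl]-5-methoxyphenyl}ethan-1-ol, via benzylzinc chloride 7 (not isolated)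
Conditions: 6 (3.5 equiv), Zn dust, LiCl, THF, rt; then 5 (1 equiv), Pd(OAc)2 (cat.), SPhos (2-dicyclohexylphosphino-2′,6′-dimethoxybiphenyl), THF, rt → 50 °C, zinc reagent added slowly
Reagents that add atoms: 4-(benzyloxy)benzyl chloride (the second equivalent of 6 likewise used as zinc reagent 7), ClCc1ccc(OCc2ccccc2)cc1
Why: Twofold Negishi cross-coupling, in which each of the two C–Br bonds of 5 takes up one molecule of zinc reagent 7, should succeed because benzylic zinc chlorides tolerate a free hydroxyl and have no β-hydrogen to divert the coupling, and Pd(OAc)2 with SPhos is known to couple electron-rich aryl bromides flanked by two ortho substituents.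

**Step 5**
Reactants: 8 2-{3-(benzyloxy)-2,6-bis[4-(benzyloxy)benzyl]-5-methoxyphenyl}ethan-1-ol
Product: 9 1-(benzyloxy)-2,4-bis[4-(benzyloxy)benzyl]-3-(2-bromoethyl)-5-methoxybenzene
Conditions: CBr4, PPh3, CH2Cl2, 0 °C
Reagents that add atoms: carbon tetrabromide, BrC(Br)(Br)Br
Why: The Appel reaction converts an unhindered primary alcohol into the bromide under neutral conditions that leave aryl benzyl ethers untouched.

**Step 6**
Reactants: 10 2-methyl-4H-pyran-4-one; 11 4-(benzyloxy)benzyl bromide
Product: 13 2-{2-[4-(benzyloxy)phenyl]ethyl}-4H-pyran-4-one, via lithium dienolate 12 (not isolated)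
Conditions: LiN(SiMe3)2, THF, −78 °C; then 11, −78 → −20 °C
Reagents that add atoms: none
Why: Lateral (vinylogous) deprotonation of the 2-methyl group gives the extended dienolate, which should undergo SN2 alkylation at its exocyclic carbon with the reactive benzylic bromide.

**Step 7**
Reactants: 9 1-(benzyloxy)-2,4-bis[4-(benzyloxy)benzyl]-3-(2-bromoethyl)-5-methoxybenzene; 13 2-{2-[4-(benzyloxy)phenyl]ethyl}-4H-pyran-4-one
Product: 16 4-[2-(ArA)ethyl]-2-{2-[4-(benzyloxy)phenyl]ethyl}pyrylium tetrafluoroborate, via Grignard reagent 14 (not isolated), via 4H-pyran-4-ol 15 (not isolated)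
Conditions: Mg turnings, THF, rt → 40 °C; 13, LaCl3·2LiCl, THF, 0 °C; H2O, extraction into Et2O; HBF4·OEt2 (1.1 equiv), Et2O, 0 °C, brief, salt precipitated with hexane
Reagents that add atoms: tetrafluoroboric acid (as its diethyl ether complex), [H+].F[B-](F)(F)F
Why: Grignard 1,2-addition to the pyranone carbonyl followed by acid-induced loss of water is the Baeyer–Piccard type of pyrylium synthesis, and the oxophilic LaCl3·2LiCl should favour carbonyl addition over deprotonation of the acidic side chain or conjugate attack at C6.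

**Step 8**
Reactants: 16 4-[2-(ArA)ethyl]-2-{2-[4-(benzyloxy)phenyl]ethyl}pyrylium tetrafluoroborate
Product: 19 2-[4-(benzyloxy)benzyl]-5-[2-(ArA)ethyl]phenol, via 2H-pyran-2-ol 17 (not isolated), via oxo-enal 18 (not isolated)
Conditions: NaOH (2 M aq), THF, 0 °C → 60 °C, argon; then dilute HCl to pH 5
Reagents that add atoms: none
Why: Hydroxide adds to the unsubstituted C6 of the pyrylium ring, and the resulting 2H-pyran-2-ol 17 opens by a 6π electrocyclic ring opening and tautomerises to the (Z)-5-oxo-2-enal 18, the ring oxygen ending as the ketone oxygen. The ketone enolises toward the methylene of the former C2 side chain, this carbon adds to the aldehyde carbon (former C6) in an intramolecular aldol condensation, and loss of water followed by enolisation gives the phenol with C4′–C5′ as the new bond. The closest known reaction type is the alkali conversion of 2-methyl- and 2-alkylpyrylium salts into phenols, as in 2,4,6-trimethylpyrylium to 3,5-dimethylphenol. Ring B closes in a 6-(enolendo)-exo-trig mode. No stereocentre is created, since the carbinol carbon of 17 and the aldol carbinol both become sp2. The step needs this one methylene to be the only carbon nucleophile that closes, and ring size secures it: the methylene of the C4 arm and C3 could reach either carbonyl only through four-membered rings, hydroxide attack at C2 leads to the same open-chain compound, and aromatisation makes the closure irreversible.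

**Step 9**
Reactants: 19 2-[4-(benzyloxy)benzyl]-5-[2-(ArA)ethyl]phenol
Product: 20 CNP0207338.0, 5-{2-[3-hydroxy-2,6-bis(4-hydroxybenzyl)-5-methoxyphenyl]ethyl}-2-(4-hydroxybenzyl)phenol
Conditions: H2 (1 atm), Pd/C, EtOAc/MeOH, rt
Reagents that add atoms: none
Why: Catalytic hydrogenolysis cleaves the four aryl benzyl ethers, while the diarylmethane and bibenzyl C–C bonds and the methyl ether are not touched.

**Compound list**
1 | 3-bromo-5-methoxyphenol | COc1cc(O)cc(Br)c1 | starting material
2 | 1-(benzyloxy)-3-bromo-5-methoxybenzene | COc1cc(Br)cc(OCc2ccccc2)c1 | intermediate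
3 | [3-(benzyloxy)-5-methoxyphenyl]lithium | COc1cc([Li])cc(OCc2ccccc2)c1 | intermediate
4 | 2-[3-(benzyloxy)-5-methoxyphenyl]ethan-1-ol | COc1cc(CCO)cc(OCc2ccccc2)c1 | intermediate
5 | 2-[3-(benzyloxy)-2,6-dibromo-5-methoxyphenyl]ethan-1-ol | COc1cc(OCc2ccccc2)c(Br)c(CCO)c1Br | intermediate
6 | 4-(benzyloxy)benzyl chloride | ClCc1ccc(OCc2ccccc2)cc1 | starting material
7 | [4-(benzyloxy)benzyl]zinc chloride | Cl[Zn]Cc1ccc(OCc2ccccc2)cc1 | intermediate
8 | 2-{3-(benzyloxy)-2,6-bis[4-(benzyloxy)benzyl]-5-methoxyphenyl}ethan-1-ol | COc1cc(OCc2ccccc2)c(Cc2ccc(OCc3ccccc3)cc2)c(CCO)c1Cc1ccc(OCc2ccccc2)cc1 | intermediate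
9 | 1-(benzyloxy)-2,4-bis[4-(benzyloxy)benzyl]-3-(2-bromoethyl)-5-methoxybenzene | COc1cc(OCc2ccccc2)c(Cc2ccc(OCc3ccccc3)cc2)c(CCBr)c1Cc1ccc(OCc2ccccc2)cc1 | intermediate
10 | 2-methyl-4H-pyran-4-one | CC1=CC(=O)C=CO1 | starting material
11 | 4-(benzyloxy)benzyl bromide | BrCc1ccc(OCc2ccccc2)cc1 | starting material
12 | lithium 2-methylidene-2H-pyran-4-olate | C=C1C=C(O[Li])C=CO1 | intermediate
13 | 2-{2-[4-(benzyloxy)phenyl]ethyl}-4H-pyran-4-one | O=C1C=COC(CCc2ccc(OCc3ccccc3)cc2)=C1 | intermediate
14 | [2-(ArA)ethyl]magnesium bromide | COc1cc(OCc2ccccc2)c(Cc2ccc(OCc3ccccc3)cc2)c(CC[Mg]Br)c1Cc1ccc(OCc2ccccc2)cc1 | intermediate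
15 | 4-[2-(ArA)ethyl]-2-{2-[4-(benzyloxy)phenyl]ethyl}-4H-pyran-4-ol (racemic) | COc1cc(OCc2ccccc2)c(Cc2ccc(OCc3ccccc3)cc2)c(CCC2(O)C=COC(CCc3ccc(OCc4ccccc4)cc3)=C2)c1Cc1ccc(OCc2ccccc2)cc1 | intermediate
16 | 4-[2-(ArA)ethyl]-2-{2-[4-(benzyloxy)phenyl]ethyl}pyrylium tetrafluoroborate | COc1cc(OCc2ccccc2)c(Cc2ccc(OCc3ccccc3)cc2)c(CCc2cc(CCc3ccc(OCc4ccccc4)cc3)[o+]cc2)c1Cc1ccc(OCc2ccccc2)cc1.F[B-](F)(F)F | intermediate
17 | 4-[2-(ArA)ethyl]-6-{2-[4-(benzyloxy)phenyl]ethyl}-2H-pyran-2-ol (racemic) | COc1cc(OCc2ccccc2)c(Cc2ccc(OCc3ccccc3)cc2)c(CCC2=CC(O)OC(CCc3ccc(OCc4ccccc4)cc3)=C2)c1Cc1ccc(OCc2ccccc2)cc1 | intermediate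
18 | (2Z)-3-[2-(ArA)ethyl]-7-[4-(benzyloxy)phenyl]-5-oxohept-2-enal | COc1cc(OCc2ccccc2)c(Cc2ccc(OCc3ccccc3)cc2)c(CC/C(CC(=O)CCc2ccc(OCc3ccccc3)cc2)=C/C=O)c1Cc1ccc(OCc2ccccc2)cc1 | intermediate
19 | 2-[4-(benzyloxy)benzyl]-5-[2-(ArA)ethyl]phenol | COc1cc(OCc2ccccc2)c(Cc2ccc(OCc3ccccc3)cc2)c(CCc2ccc(Cc3ccc(OCc4ccccc4)cc3)c(O)c2)c1Cc1ccc(OCc2ccccc2)cc1 | intermediate
20 | CNP0207338.0, 5-{2-[3-hydroxy-2,6-bis(4-hydroxybenzyl)-5-methoxyphenyl]ethyl}-2-(4-hydroxybenzyl)phenol | COc1cc(O)c(Cc2ccc(O)cc2)c(CCc2ccc(Cc3ccc(O)cc3)c(O)c2)c1Cc1ccc(O)cc1 | target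

**Step count.** Total: 9 steps. Longest linear sequence: 8 steps (steps 1–5, 7, 8, 9); step 6 is a one-step side branch.

**Steps most likely to fail**

Step 8. The ring-opened oxo-enal may condense with itself faster than it closes, or the anhydrobase formed at the C4 arm may decompose before ring closure. In that case ring B would be built as a cyclohexenone and aromatised. The fallback sets out from bromide 9 and comes back at phenol 19. Grignard reagent 14, made from 9, is added to 3-ethoxycyclohex-2-en-1-one and the adduct is hydrolysed with dilute HCl (Stork–Danheiser transposition) to give 3-[2-(ArA)ethyl]cyclohex-2-en-1-one F1. Kinetic deprotonation at C6 with LiN(iPr)2 at −78 °C and alkylation with bromide 11 gives 6-[4-(benzyloxy)benzyl]-3-[2-(ArA)ethyl]cyclohex-2-en-1-one F2. Aerobic dehydrogenation with Pd(O2CCF3)2, 2-(dimethylamino)pyridine and TsOH under O2 in DMSO at 80 °C aromatises it to phenol 19.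

Step 7. The Grignard reagent may act as a base toward the acidic side chain of the pyranone or add in conjugate fashion at C6. The pyrylium salt, unsubstituted at C6, may be lost by hydrolytic ring opening on isolation, and the acid may start retro-Friedel–Crafts loss of a benzyl group from the electron-rich ring A. In that case ring B would be brought in ready-made. The fallback sets out from bromide 9 and comes back at target 20. For the coupling partner, 5-bromo-2-iodophenol is O-benzylated (BnBr, K2CO3, DMF) to 2-(benzyloxy)-4-bromo-1-iodobenzene F3. This couples at the iodide only with zinc reagent 7 (Pd(PPh3)4, THF, rt) to give 2-(benzyloxy)-4-bromo-1-[4-(benzyloxy)benzyl]benzene F4. Zinc insertion into bromide 9 (Zn dust, LiCl, THF, 50 °C) gives [2-(ArA)ethyl]zinc bromide F5. Negishi coupling of this alkylzinc with the aryl bromide (Pd(OAc)2, SPhos, THF, 50 °C) gives the pentabenzyl ether of the target F6. Hydrogenolysis (H2, Pd/C) then gives target 20.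

Step 4. The second oxidative addition may stall at the more hindered C–Br bond once one benzyl group is in place, and the free hydroxyl may consume zinc reagent by protonation. In that case the benzyl groups would be introduced as aldehyde adducts. The fallback sets out from dibromide 5 and comes back at alcohol 8. Silylation (TBSCl, imidazole, DMF) gives tert-butyl{2-[3-(benzyloxy)-2,6-dibromo-5-methoxyphenyl]ethoxy}dimethylsilane F7. Bromine–lithium exchange with n-BuLi at −78 °C and addition to 4-(benzyloxy)benzaldehyde, repeated once in the same flask, gives {4-(benzyloxy)-2-[2-(tert-butyldimethylsilyloxy)ethyl]-6-methoxy-1,3-phenylene}bis{[4-(benzyloxy)phenyl]methanol} F8 as a diastereomer mixture of no consequence. Ionic hydrogenation (Et3SiH, CF3CO2H, CH2Cl2, −20 °C) removes both benzhydrylic hydroxyls to give tert-butyl[2-(ArA)ethoxy]dimethylsilane F9. Any silyl ether lost under the acid would give alcohol 8 directly. Bu4NF in THF cleaves the remaining silyl ether to alcohol 8.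

**Further compounds**
F1 | step 8 | 3-[2-(ArA)ethyl]cyclohex-2-en-1-one | COc1cc(OCc2ccccc2)c(Cc2ccc(OCc3ccccc3)cc2)c(CCC2=CC(=O)CCC2)c1Cc1ccc(OCc2ccccc2)cc1
F2 | step 8 | 6-[4-(benzyloxy)benzyl]-3-[2-(ArA)ethyl]cyclohex-2-en-1-one (racemic) | COc1cc(OCc2ccccc2)c(Cc2ccc(OCc3ccccc3)cc2)c(CCC2=CC(=O)C(Cc3ccc(OCc4ccccc4)cc3)CC2)c1Cc1ccc(OCc2ccccc2)cc1
F3 | step 7 | 2-(benzyloxy)-4-bromo-1-iodobenzene | Brc1ccc(I)c(OCc2ccccc2)c1
F4 | step 7 | 2-(benzyloxy)-4-bromo-1-[4-(benzyloxy)benzyl]benzene | Brc1ccc(Cc2ccc(OCc3ccccc3)cc2)c(OCc2ccccc2)c1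
F5 | step 7 | [2-(ArA)ethyl]zinc bromide | COc1cc(OCc2ccccc2)c(Cc2ccc(OCc3ccccc3)cc2)c(CC[Zn]Br)c1Cc1ccc(OCc2ccccc2)cc1
F6 | step 7 | pentabenzyl ether of the target, 2-(benzyloxy)-1-[4-(benzyloxy)benzyl]-4-[2-(ArA)ethyl]benzene | COc1cc(OCc2ccccc2)c(Cc2ccc(OCc3ccccc3)cc2)c(CCc2ccc(Cc3ccc(OCc4ccccc4)cc3)c(OCc3ccccc3)c2)c1Cc1ccc(OCc2ccccc2)cc1
F7 | step 4 | tert-butyl{2-[3-(benzyloxy)-2,6-dibromo-5-methoxyphenyl]ethoxy}dimethylsilane | COc1cc(OCc2ccccc2)c(Br)c(CCO[Si](C)(C)C(C)(C)C)c1Br
F8 | step 4 | {4-(benzyloxy)-2-[2-(tert-butyldimethylsilyloxy)ethyl]-6-methoxy-1,3-phenylene}bis{[4-(benzyloxy)phenyl]methanol} (diastereomer mixture) | COc1cc(OCc2ccccc2)c(C(O)c2ccc(OCc3ccccc3)cc2)c(CCO[Si](C)(C)C(C)(C)C)c1C(O)c1ccc(OCc2ccccc2)cc1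
F9 | step 4 | tert-butyl[2-(ArA)ethoxy]dimethylsilane | COc1cc(OCc2ccccc2)c(Cc2ccc(OCc3ccccc3)cc2)c(CCO[Si](C)(C)C(C)(C)C)c1Cc1ccc(OCc2ccccc2)cc1
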